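**Retrosynthetic overview**
1. C2 (the acid-bearing centre, S) is set last, by carboxylate-directed asymmetric hydrogenation of the (E)-2-alkylhept-2-enoic acid.
2. That enoic acid is cut at C2=C3 (Wittig reaction with an α-allyl ylide); the furan is joined to the allyl group by hydroboration/Suzuki coupling with 3-bromofuran.
3. The aldehyde partner MeO2C–CH(CH2CH2CH=CMe2)–CH2CH2CHO comes from a bromo diester by Negishi coupling and partial ester reduction.
4. The bromo diester is the HBr/MeOH opening product of a seven-membered lactone, made by enantiotopic-group-selective Baeyer–Villiger oxidation of methyl 4-oxocyclohexanecarboxylate (sets C6); the ketone comes from methylparaben by partial hydrogenation.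
5. Rings: no ring of the target is built (the furan is brought in intact); cyclohexanone, seven-membered lactone and five-membered lactone are formed in that order and all are opened again.

Assumption: the SMILES is read as the (2S,6R) acid (C2 bears CO2H, C6 bears CO2Me), and the two enzymes of step 2 are bought as catalogue biocatalysts.

Step 1
Reactants: 1 methyl 4-hydroxybenzoate
Product: 2 methyl 4-oxocyclohexane-1-carboxylate
Conditions: H2 (10 bar), 5% Pd/C, AlCl3 (10 mol%), CH2Cl2, 50 °C
Reagents that add atoms: none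
Why: Palladium-catalysed partial arene hydrogenation of a phenol stops at the cyclohexanone because Pd reduces ketones only slowly and the Lewis acid binds the ketone formed, and no stereocentre is created.

Step 2
Reactants: 2 methyl 4-oxocyclohexane-1-carboxylate
Product: 3 methyl (4R)-7-oxooxepane-4-carboxylate
Conditions: Baeyer–Villiger monooxygenase (purified; (R)-selective clone picked from a cyclohexanone-/cyclopentanone-monooxygenase panel), NADP+ (cat.), phosphite dehydrogenase, Na2HPO3, air, Tris buffer pH 8, 25 °C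
Reagents that add atoms: dioxygen, O=O
Why: Enzymatic Baeyer–Villiger oxidation used as a desymmetrization, in which the chiral active site lets only one of the two enantiotopic ring C–C(=O) bonds migrate to oxygen, so the prochiral carbon becomes the (R)-stereocentre (the later C6 of the target), as is well established for 4-alkyl- and 4-heteroatom-substituted cyclohexanones.

Step 3
Reactants: 3 methyl (4R)-7-oxooxepane-4-carboxylate
Product: 5 dimethyl (2R)-2-(2-bromoethyl)pentanedioate, via γ-lactone ester 4 (not isolated)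
Conditions: HBr (g, sat.), MeOH, 0 °C → rt, 24 h
Reagents that add atoms: hydrogen bromide, Br; methanol, CO
Why: Acid-mediated lactone opening (the γ-butyrolactone → 4-bromobutanoate reaction), in which methanolysis and translactonization give the five-membered lactone 4, bromide opens its protonated form by SN2 attack at the O–CH2 carbon and methanol esterifies the carboxyl, so no bond at the stereocentre is touched and the configuration is retained.

Step 4
Reactants: 5 dimethyl (2R)-2-(2-bromoethyl)pentanedioate; 6 1-bromo-2-methylprop-1-ene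
Product: 8 dimethyl (2S)-2-(4-methylpent-3-en-1-yl)pentanedioate, via alkylzinc bromide 7 (not isolated)
Conditions: Zn dust (1.5 equiv), I2 (5 mol%), DMA, 70 °C; then 6 (1.3 equiv), Pd(OAc)2 (2 mol%), SPhos (4 mol%), THF, 50 °C
Reagents that add atoms: none
Why: Negishi sp3–sp2 cross-coupling, in which zinc inserts into the primary C–Br bond to give an ester-tolerant alkylzinc bromide that couples with the alkenyl bromide under palladium catalysis, building the 4-methylpent-3-enyl arm without touching the stereocentre (its descriptor becomes S only through the CIP ranking).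

Step 5
Reactants: 8 dimethyl (2S)-2-(4-methylpent-3-en-1-yl)pentanedioate
Product: 9 methyl (2S)-6-methyl-2-(3-oxopropyl)hept-5-enoate
Conditions: i-Bu2AlH (1.05 equiv), toluene, −78 °C; MeOH, then aq. KNaC4H4O6
Reagents that add atoms: none
Why: Partial ester reduction with i-Bu2AlH at −78 °C stops at the aldehyde oxidation level and is expected to occur at the unbranched CH2CH2CO2Me group because the other ester is shielded by its α-branch, the stereocentre not being involved.

Step 6
Reactants: 10 tert-butyl 2-(triphenyl-λ5-phosphanylidene)acetate; 11 3-bromoprop-1-ene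
Product: 13 tert-butyl 2-(triphenyl-λ5-phosphanylidene)pent-4-enoate, via phosphonium bromide 12 (not isolated)
Conditions: EtOAc, reflux; then 1 M NaOH, CH2Cl2, 0 °C
Reagents that add atoms: none
Why: C-Alkylation of an ester-stabilized phosphorus ylide by SN2 attack on the allylic bromide gives phosphonium salt 12, from which hydroxide removes the remaining α-proton to give the substituted ylide, and no stereocentre is formed.

Step 7
Reactants: 9 methyl (2S)-6-methyl-2-(3-oxopropyl)hept-5-enoate; 13 tert-butyl 2-(triphenyl-λ5-phosphanylidene)pent-4-enoate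
Product: 14 1-tert-butyl 7-methyl (2E,6S)-6-(4-methylpent-3-en-1-yl)-2-(prop-2-en-1-yl)hept-2-enedioate
Conditions: toluene, 90 °C, 16 h
Reagents that add atoms: none
Why: Wittig olefination with an α-substituted ester-stabilized ylide is E-selective (CO2t-Bu trans to the new chain, E/Z ≥ 95:5 expected, the minor isomer removed by chromatography), and the neutral conditions do not epimerize the α-ester stereocentre.

Step 8
Reactants: 14 1-tert-butyl 7-methyl (2E,6S)-6-(4-methylpent-3-en-1-yl)-2-(prop-2-en-1-yl)hept-2-enedioate; 15 3-bromofuran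
Product: 17 1-tert-butyl 7-methyl (2E,6S)-2-[3-(furan-3-yl)propyl]-6-(4-methylpent-3-en-1-yl)hept-2-enedioate, via alkylborane 16 (not isolated)
Conditions: 9-BBN (1.1 equiv), THF, 0 °C → rt; then 15 (1.3 equiv), PdCl2(dppf) (3 mol%), K3PO4 (3 M aq.), DMF, 50 °C
Reagents that add atoms: none
Why: Hydroboration followed by B-alkyl Suzuki–Miyaura coupling, in which 9-BBN adds anti-Markovnikov only to the monosubstituted olefin (the trisubstituted and the conjugated double bonds react far more slowly) and the alkylborane 16 is coupled with 3-bromofuran under palladium catalysis, leaving the E-olefin and the stereocentre unchanged.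

Step 9
Reactants: 17 1-tert-butyl 7-methyl (2E,6S)-2-[3-(furan-3-yl)propyl]-6-(4-methylpent-3-en-1-yl)hept-2-enedioate
Product: 19 (2E,6S)-2-[3-(furan-3-yl)propyl]-7-methoxy-6-(4-methylpent-3-en-1-yl)-7-oxohept-2-enoic acid, via trimethylsilyl ester 18 (not isolated)
Conditions: Me3SiOTf (2 equiv), 2,6-lutidine (3 equiv), CH2Cl2, 0 °C → rt; then H2O, pH 4
Reagents that add atoms: none
Why: Silyl triflate-mediated tert-butyl ester cleavage, in which O-silylation is followed by loss of the tert-butyl cation that lutidine converts to isobutene before it can attack the furan or the olefin, silyl ester 18 being hydrolysed on work-up while the methyl ester is untouched.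

Step 10
Reactants: 19 (2E,6S)-2-[3-(furan-3-yl)propyl]-7-methoxy-6-(4-methylpent-3-en-1-yl)-7-oxohept-2-enoic acid
Product: 20 (2S,6R)-2-[3-(furan-3-yl)propyl]-7-methoxy-6-(4-methylpent-3-en-1-yl)-7-oxoheptanoic acid
Conditions: H2 (4 bar), Ru(OAc)2[(R)-H8-BINAP] (1 mol%), MeOH, 20 °C
Reagents that add atoms: none
Why: Carboxylate-directed asymmetric hydrogenation of an (E)-2-alkylalk-2-enoic acid (Noyori–Takaya type) delivers H2 to one face of the conjugated double bond only, setting C2 as S under catalyst control independently of the remote C6 centre (the (R)-ligand is chosen by analogy with tiglic acid, which gives (S)-2-methylbutanoic acid with the (S)-ligand, the descriptor being inverted here by the CIP ranks of the two chains), while the isolated trisubstituted olefin, the furan and the methyl ester are inert.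

**Compound list**
1 | methyl 4-hydroxybenzoate | COC(=O)c1ccc(O)cc1 | starting material
2 | methyl 4-oxocyclohexane-1-carboxylate | COC(=O)C1CCC(=O)CC1 | intermediate
3 | methyl (4R)-7-oxooxepane-4-carboxylate | COC(=O)[C@H]1CCOC(=O)CC1 | intermediate
4 | methyl 3-[(3R)-2-oxooxolan-3-yl]propanoate | COC(=O)CC[C@@H]1CCOC1=O | intermediate
5 | dimethyl (2R)-2-(2-bromoethyl)pentanedioate | COC(=O)[C@@H](CCBr)CCC(=O)OC | intermediate
6 | 1-bromo-2-methylprop-1-ene | CC(C)=CBr | starting material
7 | bromo[(3R)-5-methoxy-3-(methoxycarbonyl)-5-oxopentyl]zinc | COC(=O)[C@@H](CC[Zn]Br)CCC(=O)OC | intermediate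
8 | dimethyl (2S)-2-(4-methylpent-3-en-1-yl)pentanedioate | COC(=O)[C@@H](CCC=C(C)C)CCC(=O)OC | intermediate
9 | methyl (2S)-6-methyl-2-(3-oxopropyl)hept-5-enoate | COC(=O)[C@@H](CCC=C(C)C)CCC=O | intermediate
10 | tert-butyl 2-(triphenyl-λ5-phosphanylidene)acetate | CC(C)(C)OC(=O)C=P(c1ccccc1)(c1ccccc1)c1ccccc1 | starting material
11 | 3-bromoprop-1-ene | C=CCBr | starting material
12 | (1-tert-butoxy-1-oxopent-4-en-2-yl)triphenylphosphonium bromide | CC(C)(C)OC(=O)C(CC=C)[P+](c1ccccc1)(c1ccccc1)c1ccccc1.[Br-] | intermediate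
13 | tert-butyl 2-(triphenyl-λ5-phosphanylidene)pent-4-enoate | CC(C)(C)OC(=O)C(CC=C)=P(c1ccccc1)(c1ccccc1)c1ccccc1 | intermediate
14 | 1-tert-butyl 7-methyl (2E,6S)-6-(4-methylpent-3-en-1-yl)-2-(prop-2-en-1-yl)hept-2-enedioate | COC(=O)[C@@H](CCC=C(C)C)CC/C=C(\CC=C)C(=O)OC(C)(C)C | intermediate
15 | 3-bromofuran | Brc1ccoc1 | starting material
16 | 1-tert-butyl 7-methyl (2E,6S)-2-[3-(9-borabicyclo[3.3.1]nonan-9-yl)propyl]-6-(4-methylpent-3-en-1-yl)hept-2-enedioate | COC(=O)[C@@H](CCC=C(C)C)CC/C=C(\CCCB1C2CCCC1CCC2)C(=O)OC(C)(C)C | intermediate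
17 | 1-tert-butyl 7-methyl (2E,6S)-2-[3-(furan-3-yl)propyl]-6-(4-methylpent-3-en-1-yl)hept-2-enedioate | COC(=O)[C@@H](CCC=C(C)C)CC/C=C(\CCCc1ccoc1)C(=O)OC(C)(C)C | intermediate
18 | 7-methyl 1-(trimethylsilyl) (2E,6S)-2-[3-(furan-3-yl)propyl]-6-(4-methylpent-3-en-1-yl)hept-2-enedioate | COC(=O)[C@@H](CCC=C(C)C)CC/C=C(\CCCc1ccoc1)C(=O)O[Si](C)(C)C | intermediate
19 | (2E,6S)-2-[3-(furan-3-yl)propyl]-7-methoxy-6-(4-methylpent-3-en-1-yl)-7-oxohept-2-enoic acid | COC(=O)[C@@H](CCC=C(C)C)CC/C=C(\CCCc1ccoc1)C(=O)O | intermediate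
20 | (2S,6R)-2-[3-(furan-3-yl)propyl]-7-methoxy-6-(4-methylpent-3-en-1-yl)-7-oxoheptanoic acid | COC(=O)[C@@H](CCC=C(C)C)CCC[C@@H](CCCc1ccoc1)C(=O)O | target

**Step count and risks**
Total: 10 steps. Longest linear sequence: 9 steps (steps 1–5 and 7–10, from methyl 4-hydroxybenzoate).

The three steps most likely to fail:

Step 2. An ester-bearing ketone is at the edge of the usual substrate range of these monooxygenases, and the common Acinetobacter cyclohexanone monooxygenase is expected to give the opposite antipode, so the route depends on finding an (R)-selective clone with high ee. The fallback sets out from 6 and comes back at 8, setting C6 by auxiliary-controlled Michael addition instead of desymmetrization. Compound 6 is coupled (Pd(PPh3)4, THF) with commercial (4-ethoxy-4-oxobutyl)zinc bromide to ethyl 6-methylhept-5-enoate F1, which LiOH hydrolyses to 6-methylhept-5-enoic acid F2. F2 is N-acylated (DCC, DMAP) onto (R)-4-benzyl-1,3-oxazolidin-2-one to give (4R)-4-benzyl-3-(6-methylhept-5-enoyl)-1,3-oxazolidin-2-one F3. Its chlorotitanium enolate (TiCl4, i-Pr2NEt, CH2Cl2, −78 → 0 °C) adds to methyl acrylate anti to the benzyl group to give methyl (4S)-4-{[(4R)-4-benzyl-2-oxo-1,3-oxazolidin-3-yl]carbonyl}-8-methylnon-7-enoate F4, and MeOMgBr in MeOH at 0 °C releases the auxiliary and gives 8.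

Step 5. The two methyl esters differ only by the α-branch, so over-reduction or attack at the wrong ester may lower the yield. The fallback sets out from 8 and comes back at 9. Pig-liver esterase (pH 7 buffer) hydrolyses only the unhindered ester to (4S)-4-(methoxycarbonyl)-8-methylnon-7-enoic acid F5. EtSH, DCC and DMAP convert it to methyl (2S)-2-[3-(ethylsulfanyl)-3-oxopropyl]-6-methylhept-5-enoate F6, and Fukuyama reduction (Et3SiH, Pd/C, acetone) gives 9.

Step 10. The facial sense and ee are extrapolated from 2-methyl-substituted acids to a much longer α-chain and must be confirmed on the first run (the ligand antipode is the remedy if the sense is reversed); any Z-acid carried over from step 7 would give the C2 epimer. The fallback sets out from 9 and 15 and comes back at 20, making the C2 centre by auxiliary-controlled alkylation instead of hydrogenation. NaBH4 reduces 9 to methyl (2S)-2-(3-hydroxypropyl)-6-methylhept-5-enoate F7, and Tf2O/2,6-lutidine gives methyl (2S)-6-methyl-2-{3-[(trifluoromethanesulfonyl)oxy]propyl}hept-5-enoate F8. Separately, commercial (4S)-4-benzyl-3-(pent-4-enoyl)-1,3-oxazolidin-2-one is hydroborated with 9-BBN to (4S)-4-benzyl-3-[5-(9-borabicyclo[3.3.1]nonan-9-yl)pentanoyl]-1,3-oxazolidin-2-one F9 and coupled with 15 (PdCl2(dppf), K3PO4) to (4S)-4-benzyl-3-[5-(furan-3-yl)pentanoyl]-1,3-oxazolidin-2-one F10. The sodium enolate of F10 (NaN(SiMe3)2, THF, −78 °C) is alkylated by F8 anti to the benzyl group to give methyl (2R,6S)-6-{[(4S)-4-benzyl-2-oxo-1,3-oxazolidin-3-yl]carbonyl}-9-(furan-3-yl)-2-(4-methylpent-3-en-1-yl)nonanoate F11, and LiOH/H2O2 at 0 °C cleaves only the imide to give 20.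

**Further compounds**
F1 | step 2 | ethyl 6-methylhept-5-enoate | CCOC(=O)CCCC=C(C)C
F2 | step 2 | 6-methylhept-5-enoic acid | OC(=O)CCCC=C(C)C
F3 | step 2 | (4R)-4-benzyl-3-(6-methylhept-5-enoyl)-1,3-oxazolidin-2-one | CC(C)=CCCCC(=O)N1[C@H](Cc2ccccc2)COC1=O
F4 | step 2 | methyl (4S)-4-{[(4R)-4-benzyl-2-oxo-1,3-oxazolidin-3-yl]carbonyl}-8-methylnon-7-enoate | COC(=O)CC[C@H](CCC=C(C)C)C(=O)N1[C@H](Cc2ccccc2)COC1=O
F5 | step 5 | (4S)-4-(methoxycarbonyl)-8-methylnon-7-enoic acid | COC(=O)[C@@H](CCC=C(C)C)CCC(=O)O
F6 | step 5 | methyl (2S)-2-[3-(ethylsulfanyl)-3-oxopropyl]-6-methylhept-5-enoate | COC(=O)[C@@H](CCC=C(C)C)CCC(=O)SCC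
F7 | step 10 | methyl (2S)-2-(3-hydroxypropyl)-6-methylhept-5-enoate | COC(=O)[C@@H](CCC=C(C)C)CCCO
F8 | step 10 | methyl (2S)-6-methyl-2-{3-[(trifluoromethanesulfonyl)oxy]propyl}hept-5-enoate | COC(=O)[C@@H](CCC=C(C)C)CCCOS(=O)(=O)C(F)(F)F
F9 | step 10 | (4S)-4-benzyl-3-[5-(9-borabicyclo[3.3.1]nonan-9-yl)pentanoyl]-1,3-oxazolidin-2-one | O=C(CCCCB1C2CCCC1CCC2)N1[C@@H](Cc2ccccc2)COC1=O
F10 | step 10 | (4S)-4-benzyl-3-[5-(furan-3-yl)pentanoyl]-1,3-oxazolidin-2-one | O=C(CCCCc1ccoc1)N1[C@@H](Cc2ccccc2)COC1=O
F11 | step 10 | methyl (2R,6S)-6-{[(4S)-4-benzyl-2-oxo-1,3-oxazolidin-3-yl]carbonyl}-9-(furan-3-yl)-2-(4-methylpent-3-en-1-yl)nonanoate | COC(=O)[C@@H](CCC=C(C)C)CCC[C@@H](CCCc1ccoc1)C(=O)N1[C@@H](Cc2ccccc2)COC1=O
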